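## Structural features

The target is a C2-symmetric dimer. Two α-hydroxy-α,β-bis(arylmethyl)-γ-butyrolactone halves are held together only by the aryl–aryl bond between the two ring B carbons C5, each ortho to a phenolic hydroxyl (a 2,2'-biphenol). In each half the lactone (O, C9', C8', C8, C9) carries at C8' the ring B methylene C7', and at C8 a tertiary hydroxyl together with the ring A methylene C7 (ring A is the outer 4-hydroxy-3-methoxyphenyl ring). C8 (R) and C8' (R) are neighbours; the two arylmethyl groups are trans on the lactone and the C8 hydroxyl is cis to C7'. The fragile parts are the four electron-rich free phenols (the biphenol pair oxidises easily), the base-labile lactones and the electron-rich benzylic positions. The real difficulty is the fully substituted carbinol C8 next to C8'. Oxygenation of a lactone enolate would bring the oxygen in anti to the C8' substituent, which is the wrong face. Every stereoselective event also has to occur twice, so imperfect control produces unsymmetrical diastereomers. The key step exploits the fact that C8 bears oxygen while its neighbour C7 is a CH2 bonded to ring A. That is the pattern left when an aryl nucleophile opens a C8–C7 epoxide at its unsubstituted carbon, so C8 can be set earlier, in an open chain, by a reagent.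

## Logic of the disconnections

**24 to 22.** The two lactone acyl–oxygen bonds (C9–O–C9') and six benzyl–oxygen bonds are cut. Opening the lactone gives an acyclic α-hydroxy ester whose C8 can be built without ring constraints. Placing benzyl on all four phenols and on both C9' oxygens lets one hydrogenolysis unmask everything, and the freed C9' hydroxyls of 23 then close the rings. The forward step must leave the benzylic C7 and C7' carbon–carbon bonds alone, and only the C9' hydroxyl may cyclise.

**22 to 18 and 21.** Both C7–C(ring A) bonds are cut. This removes ring A twice and leaves a bis-epoxide and a single aryl Grignard reagent that is used at both ends. No stereocentre is formed. The forward step must attack C7 only and must spare the esters.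

**18 to 15.** No skeletal bond is cut; C9 is taken back from ester (18) through acid (17) and aldehyde (16) to carbinol (15). The carbinol is what a directed epoxidation needs, and the ester is what blocks epoxide migration during the organometallic step. The oxidation must not open the epoxide.

**15 to 14.** The C8–O and C7–O bonds of both oxiranes are cut, one oxygen atom per half. This returns a 1,1-disubstituted allylic alcohol in which the only stereocentres are the two C8' centres. The forward step needs a reagent whose facial preference overrides the bias of C8', twice.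

**14 to 12.** The C8=C7 bond is cut, C7 being a one-carbon unit added to the α-carbon of an aldehyde; 13 lies between, related to 14 by 1,2-reduction. The forward methylenation must not move the new double bond into conjugation at the expense of C8'.

**12 to 9.** The aldehyde carbon C9 is traced to the inner carbon of an allyl group (10), with one carbon lost on cleavage, and the C9' benzyl ether is traced to alcohol 9. The cleavage has to spare the electron-rich rings.

**9 to 7 and 4.** Both C7'–C8' bonds are cut, after returning the C9' carbinol to an acyl group bound to a chiral auxiliary (8). The benzylic carbons of ring B are ideal electrophiles, and one dibromide meets two equivalents of one chiral enolate. The alkylation must set C8' with high face selectivity at both ends, and the auxiliary must leave without epimerisation.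

**To the starting materials.** 4 goes back through 3 and 2 to 1 by changes of functional group only, so the biaryl bond and the oxygenation pattern are bought. 7 is cut at the N–acyl bond to 5 and 6. 21 goes back through 20 to 19.

## Other disconnections considered

**Alternative 1:** The cut is at both C8–O bonds. In the forward step CF3CO3H would oxidise the bis(α-acetyl lactone) tetrapivalate A1, and the quaternary C8 would migrate from the acetyl carbon to oxygen with retention, giving the bis(tertiary acetate) A2.
- *In favour:* C8 would be set by benzylating the α-acetyl lactone enolate anti to C7'. That naturally preferred face puts ring A trans and the acetyl group (the future oxygen) cis to C7', so the bias that defeats enolate hydroxylation becomes an asset. The lactone exists from the start, so C9 and C9' need no changes of oxidation level. In step economy this plan is the better one.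
- *Against:* the migrating carbon is α to the lactone carbonyl and electron-poor, so methyl migration and slow conversion would compete. A strongly acidic peracid must also spare four oxygenated arenes, which is why the electron-withdrawing pivalates are needed. The final solvolysis must remove a hindered tertiary acetate and four pivalates without leaving the lactones open.
- *Comparison:* on structure the two plans are equal in being two-directional and in relaying a pre-set C8'. On mechanism the alternative controls C8 through a cyclic substrate bias, which is at least as predictable as the reagent control in step 11. Its weak point is an oxidising, acidic step on an electron-rich molecule, which is judged a larger risk than the mild organometallic step of the chosen plan.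

**Alternative 2:** The cut is at both C7'–C(ring B) bonds. The iodomethyl lactone A3 would be turned into the alkylzinc iodide A4, which would couple twice with the biaryl bis(triflate) A5 under Pd2(dba)3 and SPhos to give the fully protected target A6.
- *In favour:* this is the most convergent plan and the dimer is formed last. Both stereocentres are set on a monomer, so an enantiopure A3 can give only the C2 dimer and no statistical diastereomers. On convergence and on this point the alternative is the better one.
- *Against:* A3 already contains the C8 carbinol, so the central problem is only moved to the monomer and still needs an answer such as the epoxide logic used here. After transmetalation to divalent palladium the alkyl group has a β-hydrogen at C8', so β-hydride elimination would compete. Two successive oxidative additions into electron-rich aryl triflates are required. A5 needs the formyl carbons of the biaryl degraded to phenols.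
- *Comparison:* on structure it does not simplify C8. On mechanism it uses a cross-coupling cycle between zerovalent and divalent palladium at an sp3 carbon, against an SN2 cuprate opening here. Its longest linear sequence would be shorter, but the total count is expected to be similar or higher.

**Alternative 3:** The cut is at both C8'–C9' bonds. (iPrO)Me2SiCH2MgCl with CuBr·SMe2 and Me3SiCl would add to both butenolides of A7 trans to the γ-aryl group, giving A8. Tamao–Fleming oxidation, hydrogenolysis of the benzylic lactone C–O bond and relactonisation onto the new C9' hydroxyl would then lead to the bis(β-arylmethyl lactone) A9.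
- *In favour:* conjugate addition anti to a γ-substituent of a butenolide is highly predictable, and the directing C7'–O bond is erased afterwards. C8' would be set without a stoichiometric auxiliary, which equals or betters step 5 in atom economy if A7 is available as one enantiomer.
- *Against:* only C8' is solved. From A9 the ring A benzyl group and the C8 oxygen must still be put on the lactone α-carbon, and oxygenation of that enolate prefers the face anti to C7', the wrong one. Reversing the order (oxygen first, benzyl second) would repair this but needs alkylation of a hindered α-oxygenated enolate. The γ-hydrogen of A7 is benzylic and vinylogously acidic, so racemisation under basic, silylating conditions is a risk. The hydrogenolysis also strips the aryl benzyl ethers, which would have to be replaced.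
- *Comparison:* on structure the alternative leaves the harder centre open. On mechanism it relies on substrate control in a ring, the chosen plan on an auxiliary and a catalyst. Once the C8 steps are added it is expected to be longer.

Key step: step 16

Remarks on the chemistry:
- Lignan numbering is used for each half: ring A–C7–C8(OH)–C9(=O)–O–C9'–C8'–C7'–ring B, with the two ring B units joined at C5.
- The oxirane carbon C8 of 15 must be R. The titanium–L-(+)-tartrate reagent gives (2S)-epoxy alcohols from allylic alcohols when the oxirane CH2 outranks the carbinol carbon and the carbinol carbon outranks the 2-substituent, as is the case here. The D-(−)-ester, CCOC(=O)[C@@H](O)[C@H](O)C(=O)OCC, is therefore used as ligand; the L-(+)-ester would lead to the C8 epimers. The ligand carries no number.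
- The C9' oxygen is carried as a benzyl ether, not as a silyl ether. It survives every step, cannot migrate to the C8 alkoxide, and falls in the same hydrogenolysis as the phenol ethers, so a single step follows the key step.

## Route

Step 1
Reactants: 1 dehydrodivanillin
Product: 2 6,6'-bis(benzyloxy)-5,5'-dimethoxybiphenyl-3,3'-dicarbaldehyde
Conditions: BnBr, K2CO3, DMF, 60 °C
Reagents that add atoms: benzyl bromide BrCc1ccccc1
Why: Williamson etherification of both phenols; K2CO3 in DMF should suffice for the hindered biphenol and the aldehydes are not affected.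

Step 2
Reactants: 2 6,6'-bis(benzyloxy)-5,5'-dimethoxybiphenyl-3,3'-dicarbaldehyde
Product: 3 [6,6'-bis(benzyloxy)-5,5'-dimethoxybiphenyl-3,3'-diyl]dimethanol
Conditions: NaBH4, THF–MeOH, 0 °C
Reagents that add atoms: none
Why: Hydride reduction of the aryl aldehydes to benzylic alcohols; benzyl ethers are inert to NaBH4.

Step 3
Reactants: 3 [6,6'-bis(benzyloxy)-5,5'-dimethoxybiphenyl-3,3'-diyl]dimethanol
Product: 4 2,2'-bis(benzyloxy)-5,5'-bis(bromomethyl)-3,3'-dimethoxybiphenyl
Conditions: PBr3, CH2Cl2, 0 °C; used crude
Reagents that add atoms: phosphorus tribromide BrP(Br)Br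
Why: Bromination of the benzylic alcohols through their phosphite esters with displacement by bromide; the para-alkoxybenzyl bromide ionises easily and should be used at once.

Step 4
Reactants: 5 (4S)-4-benzyl-1,3-oxazolidin-2-one; 6 pent-4-enoyl chloride
Product: 7 (4S)-4-benzyl-3-(pent-4-enoyl)-1,3-oxazolidin-2-one
Conditions: n-BuLi, THF, −78 °C; then 6, −78 → 0 °C
Reagents that add atoms: none
Why: N-acylation of the lithiated oxazolidinone by the acid chloride; no stereocentre is formed and C4 of the auxiliary is not at risk.

Step 5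
Reactants: 7 (4S)-4-benzyl-3-(pent-4-enoyl)-1,3-oxazolidin-2-one (2.4 equiv); 4 2,2'-bis(benzyloxy)-5,5'-bis(bromomethyl)-3,3'-dimethoxybiphenyl
Product: 8 2,2'-bis(benzyloxy)-3,3'-dimethoxy-5,5'-bis{(2R)-2-[(4S)-4-benzyl-2-oxo-1,3-oxazolidine-3-carbonyl]pent-4-en-1-yl}biphenyl
Conditions: NaN(SiMe3)2, THF, −78 °C; then 4, −78 → −40 °C
Reagents that add atoms: none
Why: Evans asymmetric alkylation: each benzylic bromide attacks the chelated (Z)-sodium enolate on the face opposite the C4 benzyl group of the (S)-auxiliary, which sets both C8' centres (R in 8). Material alkylated on the wrong face at one end is a diastereomer while the auxiliary is attached and should be removable by chromatography.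

Step 6
Reactants: 8 2,2'-bis(benzyloxy)-3,3'-dimethoxy-5,5'-bis{(2R)-2-[(4S)-4-benzyl-2-oxo-1,3-oxazolidine-3-carbonyl]pent-4-en-1-yl}biphenyl
Product: 9 2,2'-bis(benzyloxy)-5,5'-bis[(2R)-2-(hydroxymethyl)pent-4-en-1-yl]-3,3'-dimethoxybiphenyl
Conditions: LiBH4, THF–MeOH, 0 °C → rt
Reagents that add atoms: none
Why: Reductive cleavage of the N-acyl oxazolidinone at the exocyclic carbonyl gives the primary alcohol (C9') and releases the auxiliary 5; C8' is not enolised under these conditions.

Step 7
Reactants: 9 2,2'-bis(benzyloxy)-5,5'-bis[(2R)-2-(hydroxymethyl)pent-4-en-1-yl]-3,3'-dimethoxybiphenyl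
Product: 10 2,2'-bis(benzyloxy)-5,5'-bis{(2R)-2-[(benzyloxy)methyl]pent-4-en-1-yl}-3,3'-dimethoxybiphenyl
Conditions: NaH, BnBr, Bu4NI (cat.), THF–DMF, 0 °C → rt
Reagents that add atoms: benzyl bromide BrCc1ccccc1
Why: Williamson benzylation of the primary alkoxide; the ether masks C9' until the final hydrogenolysis.

Step 8
Reactants: 10 2,2'-bis(benzyloxy)-5,5'-bis{(2R)-2-[(benzyloxy)methyl]pent-4-en-1-yl}-3,3'-dimethoxybiphenyl
Product: 12 2,2'-bis(benzyloxy)-5,5'-bis{(2S)-2-[(benzyloxy)methyl]-4-oxobutyl}-3,3'-dimethoxybiphenyl, via bis(vicinal diol) 11 (not isolated)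
Conditions: OsO4 (cat.), NaIO4, 2,6-lutidine, dioxane–H2O (3:1), rt
Reagents that add atoms: osmium tetroxide O=[Os](=O)(=O)=O (transfers the oxygen atoms, regenerated in the flask); sodium periodate [Na+].[O-]I(=O)(=O)=O
Why: Lemieux–Johnson oxidation: catalytic OsO4 dihydroxylates each terminal alkene and NaIO4 cleaves diol 11 and reoxidises osmium. 2,6-Lutidine limits over-oxidation, and the arenes and benzyl ethers are not attacked.

Step 9
Reactants: 12 2,2'-bis(benzyloxy)-5,5'-bis{(2S)-2-[(benzyloxy)methyl]-4-oxobutyl}-3,3'-dimethoxybiphenyl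
Product: 13 2,2'-bis(benzyloxy)-5,5'-bis{(2S)-2-[(benzyloxy)methyl]-3-formylbut-3-en-1-yl}-3,3'-dimethoxybiphenyl
Conditions: 37% aq. CH2O, pyrrolidine (cat.), EtCO2H (cat.), i-PrOH, 45 °C
Reagents that add atoms: formaldehyde C=O
Why: Amine-catalysed Mannich-type α-methylenation (enamine plus formaldehyde iminium ion, then elimination) places C7 on C8. C8' lies one carbon from the reacting centre, and the mild, weakly acidic medium should not move the double bond into conjugation through C8'.

Step 10
Reactants: 13 2,2'-bis(benzyloxy)-5,5'-bis{(2S)-2-[(benzyloxy)methyl]-3-formylbut-3-en-1-yl}-3,3'-dimethoxybiphenyl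
Product: 14 2,2'-bis(benzyloxy)-5,5'-bis{(2S)-2-[(benzyloxy)methyl]-3-(hydroxymethyl)but-3-en-1-yl}-3,3'-dimethoxybiphenyl
Conditions: NaBH4, CeCl3·7H2O, MeOH, −40 → 0 °C
Reagents that add atoms: none
Why: Luche 1,2-reduction of the α-substituted acrolein; the cerium-modified borohydride avoids conjugate reduction and C8' is untouched.

Step 11
Reactants: 14 2,2'-bis(benzyloxy)-5,5'-bis{(2S)-2-[(benzyloxy)methyl]-3-(hydroxymethyl)but-3-en-1-yl}-3,3'-dimethoxybiphenyl
Product: 15 2,2'-bis(benzyloxy)-5,5'-bis{(2R)-3-(benzyloxy)-2-[(2R)-2-(hydroxymethyl)oxiran-2-yl]propyl}-3,3'-dimethoxybiphenyl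
Conditions: Ti(OiPr)4 (cat.), D-(−)-diethyl tartrate (cat.), t-BuOOH, 4 Å MS, CH2Cl2, −20 °C
Reagents that add atoms: tert-butyl hydroperoxide CC(C)(C)OO
Why: Sharpless asymmetric epoxidation: the allylic alkoxide binds to the titanium–tartrate complex, and the D-(−)-tartrate directs the peroxide oxygen to the face that makes the oxirane carbon C8 R. The catalyst is expected to override the weak bias of C8'. Catalytic loading with molecular sieves limits opening of the sensitive 2,2-disubstituted epoxy alcohol.

Step 12
Reactants: 15 2,2'-bis(benzyloxy)-5,5'-bis{(2R)-3-(benzyloxy)-2-[(2R)-2-(hydroxymethyl)oxiran-2-yl]propyl}-3,3'-dimethoxybiphenyl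
Product: 17 2,2'-bis(benzyloxy)-5,5'-bis{(2R)-3-(benzyloxy)-2-[(2S)-2-carboxyoxiran-2-yl]propyl}-3,3'-dimethoxybiphenyl, via bis(epoxy aldehyde) 16 (not isolated)
Conditions: TEMPO (cat.), PhI(OAc)2, MeCN–H2O (1:1), rt
Reagents that add atoms: water O
Why: Oxoammonium (TEMPO) oxidation with PhI(OAc)2 as terminal oxidant takes each primary alcohol to aldehyde 16 and, through its hydrate, to the acid. C8 is quaternary and cannot epimerise (its descriptor changes only because the priorities change).

Step 13
Reactants: 17 2,2'-bis(benzyloxy)-5,5'-bis{(2R)-3-(benzyloxy)-2-[(2S)-2-carboxyoxiran-2-yl]propyl}-3,3'-dimethoxybiphenyl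
Product: 18 2,2'-bis(benzyloxy)-5,5'-bis{(2R)-3-(benzyloxy)-2-[(2S)-2-(methoxycarbonyl)oxiran-2-yl]propyl}-3,3'-dimethoxybiphenyl
Conditions: MeI, KHCO3, DMF, rt
Reagents that add atoms: iodomethane CI
Why: SN2 O-methylation of the carboxylate under weakly basic conditions; the epoxide and both stereocentres are unaffected.

Step 14
Reactants: 19 4-bromo-2-methoxyphenol
Product: 20 1-(benzyloxy)-4-bromo-2-methoxybenzene
Conditions: BnBr, K2CO3, acetone, reflux
Reagents that add atoms: benzyl bromide BrCc1ccccc1
Why: Williamson etherification of the phenol.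

Step 15
Reactants: 20 1-(benzyloxy)-4-bromo-2-methoxybenzene
Product: 21 [4-(benzyloxy)-3-methoxyphenyl]magnesium bromide (THF solution)
Conditions: Mg turnings (I2-activated), THF, 45 °C
Reagents that add atoms: magnesium [Mg]
Why: Grignard formation by insertion of Mg into the aryl C–Br bond; the ether groups are compatible.

Step 16
Reactants: 18 2,2'-bis(benzyloxy)-5,5'-bis{(2R)-3-(benzyloxy)-2-[(2S)-2-(methoxycarbonyl)oxiran-2-yl]propyl}-3,3'-dimethoxybiphenyl; 21 [4-(benzyloxy)-3-methoxyphenyl]magnesium bromide (about 3 equiv per epoxide)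
Product: 22 2,2'-bis(benzyloxy)-5,5'-bis{(2R,3R)-2-[(benzyloxy)methyl]-3-[4-(benzyloxy)-3-methoxybenzyl]-3-hydroxy-4-methoxy-4-oxobutyl}-3,3'-dimethoxybiphenyl
Conditions: CuI (10 mol% per epoxide), THF, −40 → −20 °C, slow addition of 21; then sat. aq. NH4Cl
Reagents that add atoms: none
Why: Transmetalation of 21 to CuI gives a magnesium aryl cuprate of monovalent copper, which attacks the epoxide CH2 (C7) from the rear in an SN2-like oxidative addition; the resulting alkyl aryl species of trivalent copper forms the C7–aryl bond by reductive elimination, returns the catalyst and leaves C8–O as a magnesium alkoxide. The closest known reaction type is the copper-catalysed opening of terminal and 2,2-disubstituted epoxides, glycidic esters included, by Grignard reagents at the less substituted carbon. No ring closes and no stereocentre is created: C8 keeps its configuration because only the C7–O bond breaks, and C8' is a spectator. Regioselectivity is secured by the substrate, since C8 is quaternary and α to an ester (blocked sterically and unfit electronically for SN2) while C7 is primary. Chemoselectivity for the epoxide over the methyl ester rests on the low temperature and on the cuprate opening being much faster than uncatalysed 1,2-addition to an ester flanked by the quaternary C8. Bromide opening promoted by MgBr2 is the other competitor and is limited by slow addition of 21 to the substrate–CuI mixture in the cold. The two epoxides react independently, so an excess of 21 should carry the two-directional process to the bis(α-hydroxy ester) after protonation.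

Step 17
Reactants: 22 2,2'-bis(benzyloxy)-5,5'-bis{(2R,3R)-2-[(benzyloxy)methyl]-3-[4-(benzyloxy)-3-methoxybenzyl]-3-hydroxy-4-methoxy-4-oxobutyl}-3,3'-dimethoxybiphenyl
Product: 24 bis-5,5-nortrachelogenin, via hexahydroxy diester 23 (not isolated)
Conditions: H2 (1 atm), Pd(OH)2/C, THF–EtOAc, rt; N2 purge, then p-TsOH·H2O (cat.), 40 °C
Reagents that add atoms: none
Why: Catalytic hydrogenolysis of the six benzyl ethers gives 23, whose C9' hydroxyl closes onto the neighbouring methyl ester in an acid-catalysed 5-exo-trig lactonisation. The C7 and C7' carbon–carbon bonds are not cleaved and both stereocentres are untouched.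

## Compound list

1 | dehydrodivanillin (6,6'-dihydroxy-5,5'-dimethoxybiphenyl-3,3'-dicarbaldehyde) | O=Cc1cc(OC)c(O)c(c1)-c1cc(C=O)cc(OC)c1O | starting material
2 | 6,6'-bis(benzyloxy)-5,5'-dimethoxybiphenyl-3,3'-dicarbaldehyde | O=Cc1cc(OC)c(OCc2ccccc2)c(c1)-c1cc(C=O)cc(OC)c1OCc1ccccc1 | intermediate
3 | [6,6'-bis(benzyloxy)-5,5'-dimethoxybiphenyl-3,3'-diyl]dimethanol | OCc1cc(OC)c(OCc2ccccc2)c(c1)-c1cc(CO)cc(OC)c1OCc1ccccc1 | intermediate
4 | 2,2'-bis(benzyloxy)-5,5'-bis(bromomethyl)-3,3'-dimethoxybiphenyl | BrCc1cc(OC)c(OCc2ccccc2)c(c1)-c1cc(CBr)cc(OC)c1OCc1ccccc1 | intermediate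
5 | (4S)-4-benzyl-1,3-oxazolidin-2-one | O=C1OC[C@H](Cc2ccccc2)N1 | starting material
6 | pent-4-enoyl chloride | C=CCCC(Cl)=O | starting material
7 | (4S)-4-benzyl-3-(pent-4-enoyl)-1,3-oxazolidin-2-one | C=CCCC(=O)N1[C@@H](Cc2ccccc2)COC1=O | intermediate
8 | 2,2'-bis(benzyloxy)-3,3'-dimethoxy-5,5'-bis{(2R)-2-[(4S)-4-benzyl-2-oxo-1,3-oxazolidine-3-carbonyl]pent-4-en-1-yl}biphenyl | c1(C[C@H](C(=O)N2[C@@H](Cc3ccccc3)COC2=O)CC=C)cc(OC)c(OCc2ccccc2)c(c1)-c1cc(C[C@H](C(=O)N2[C@@H](Cc3ccccc3)COC2=O)CC=C)cc(OC)c1OCc1ccccc1 | intermediate
9 | 2,2'-bis(benzyloxy)-5,5'-bis[(2R)-2-(hydroxymethyl)pent-4-en-1-yl]-3,3'-dimethoxybiphenyl | c1(C[C@H](CO)CC=C)cc(OC)c(OCc2ccccc2)c(c1)-c1cc(C[C@H](CO)CC=C)cc(OC)c1OCc1ccccc1 | intermediate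
10 | 2,2'-bis(benzyloxy)-5,5'-bis{(2R)-2-[(benzyloxy)methyl]pent-4-en-1-yl}-3,3'-dimethoxybiphenyl | c1(C[C@H](COCc2ccccc2)CC=C)cc(OC)c(OCc2ccccc2)c(c1)-c1cc(C[C@H](COCc2ccccc2)CC=C)cc(OC)c1OCc1ccccc1 | intermediate
11 | 2,2'-bis(benzyloxy)-5,5'-bis{(2S)-2-[(benzyloxy)methyl]-4,5-dihydroxypentyl}-3,3'-dimethoxybiphenyl (C4 carbinol epimers) | c1(C[C@H](COCc2ccccc2)CC(O)CO)cc(OC)c(OCc2ccccc2)c(c1)-c1cc(C[C@H](COCc2ccccc2)CC(O)CO)cc(OC)c1OCc1ccccc1 | intermediate
12 | 2,2'-bis(benzyloxy)-5,5'-bis{(2S)-2-[(benzyloxy)methyl]-4-oxobutyl}-3,3'-dimethoxybiphenyl | c1(C[C@H](COCc2ccccc2)CC=O)cc(OC)c(OCc2ccccc2)c(c1)-c1cc(C[C@H](COCc2ccccc2)CC=O)cc(OC)c1OCc1ccccc1 | intermediate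
13 | 2,2'-bis(benzyloxy)-5,5'-bis{(2S)-2-[(benzyloxy)methyl]-3-formylbut-3-en-1-yl}-3,3'-dimethoxybiphenyl | c1(C[C@H](COCc2ccccc2)C(=C)C=O)cc(OC)c(OCc2ccccc2)c(c1)-c1cc(C[C@H](COCc2ccccc2)C(=C)C=O)cc(OC)c1OCc1ccccc1 | intermediate
14 | 2,2'-bis(benzyloxy)-5,5'-bis{(2S)-2-[(benzyloxy)methyl]-3-(hydroxymethyl)but-3-en-1-yl}-3,3'-dimethoxybiphenyl | c1(C[C@H](COCc2ccccc2)C(=C)CO)cc(OC)c(OCc2ccccc2)c(c1)-c1cc(C[C@H](COCc2ccccc2)C(=C)CO)cc(OC)c1OCc1ccccc1 | intermediate
15 | 2,2'-bis(benzyloxy)-5,5'-bis{(2R)-3-(benzyloxy)-2-[(2R)-2-(hydroxymethyl)oxiran-2-yl]propyl}-3,3'-dimethoxybiphenyl | c1(C[C@H](COCc2ccccc2)[C@]2(CO2)CO)cc(OC)c(OCc2ccccc2)c(c1)-c1cc(C[C@H](COCc2ccccc2)[C@]2(CO2)CO)cc(OC)c1OCc1ccccc1 | intermediate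
16 | 2,2'-bis(benzyloxy)-5,5'-bis{(2R)-3-(benzyloxy)-2-[(2S)-2-formyloxiran-2-yl]propyl}-3,3'-dimethoxybiphenyl | c1(C[C@H](COCc2ccccc2)[C@]2(CO2)C=O)cc(OC)c(OCc2ccccc2)c(c1)-c1cc(C[C@H](COCc2ccccc2)[C@]2(CO2)C=O)cc(OC)c1OCc1ccccc1 | intermediate
17 | 2,2'-bis(benzyloxy)-5,5'-bis{(2R)-3-(benzyloxy)-2-[(2S)-2-carboxyoxiran-2-yl]propyl}-3,3'-dimethoxybiphenyl | c1(C[C@H](COCc2ccccc2)[C@]2(CO2)C(=O)O)cc(OC)c(OCc2ccccc2)c(c1)-c1cc(C[C@H](COCc2ccccc2)[C@]2(CO2)C(=O)O)cc(OC)c1OCc1ccccc1 | intermediate
18 | 2,2'-bis(benzyloxy)-5,5'-bis{(2R)-3-(benzyloxy)-2-[(2S)-2-(methoxycarbonyl)oxiran-2-yl]propyl}-3,3'-dimethoxybiphenyl | c1(C[C@H](COCc2ccccc2)[C@]2(CO2)C(=O)OC)cc(OC)c(OCc2ccccc2)c(c1)-c1cc(C[C@H](COCc2ccccc2)[C@]2(CO2)C(=O)OC)cc(OC)c1OCc1ccccc1 | intermediate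
19 | 4-bromo-2-methoxyphenol | COc1cc(Br)ccc1O | starting material
20 | 1-(benzyloxy)-4-bromo-2-methoxybenzene | COc1cc(Br)ccc1OCc1ccccc1 | intermediate
21 | [4-(benzyloxy)-3-methoxyphenyl]magnesium bromide | COc1cc([Mg]Br)ccc1OCc1ccccc1 | intermediate
22 | 2,2'-bis(benzyloxy)-5,5'-bis{(2R,3R)-2-[(benzyloxy)methyl]-3-[4-(benzyloxy)-3-methoxybenzyl]-3-hydroxy-4-methoxy-4-oxobutyl}-3,3'-dimethoxybiphenyl | c1(C[C@H](COCc2ccccc2)[C@@](O)(C(=O)OC)Cc2ccc(OCc3ccccc3)c(OC)c2)cc(OC)c(OCc2ccccc2)c(c1)-c1cc(C[C@H](COCc2ccccc2)[C@@](O)(C(=O)OC)Cc2ccc(OCc3ccccc3)c(OC)c2)cc(OC)c1OCc1ccccc1 | intermediate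
23 | 5,5'-bis{(2R,3R)-3-hydroxy-3-(4-hydroxy-3-methoxybenzyl)-2-(hydroxymethyl)-4-methoxy-4-oxobutyl}-3,3'-dimethoxybiphenyl-2,2'-diol | c1(C[C@H](CO)[C@@](O)(C(=O)OC)Cc2ccc(O)c(OC)c2)cc(OC)c(O)c(c1)-c1cc(C[C@H](CO)[C@@](O)(C(=O)OC)Cc2ccc(O)c(OC)c2)cc(OC)c1O | intermediate
24 | bis-5,5-nortrachelogenin, (3R,3'R,4R,4'R)-4,4'-[(6,6'-dihydroxy-5,5'-dimethoxybiphenyl-3,3'-diyl)bis(methylene)]bis[3-hydroxy-3-(4-hydroxy-3-methoxybenzyl)oxolan-2-one] | COc1cc(C[C@]2(O)C(=O)OC[C@H]2Cc2cc(OC)c(O)c(-c3cc(C[C@@H]4COC(=O)[C@@]4(O)Cc4ccc(O)c(OC)c4)cc(OC)c3O)c2)ccc1O | target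

## Step count and least certain steps

Total step count: 17. Longest linear sequence: 14 steps (steps 1–3, 5–13, 16 and 17, from 1).

**Step 16 (key step).** The most likely failures are competing addition of 21 to the methyl esters, bromide opening of the epoxides promoted by magnesium halide, and a stalled second opening. All follow from a reactive organomagnesium reagent meeting a substrate with two electrophilic sites per half. The fallback sets out from 17 and exchanges the order of esterification and opening. The first equivalents of 21 turn 17 into its bis(magnesium carboxylate), whose carbonyl carbon is inert to the Grignard reagent. The same CuI-catalysed opening at C7 (known for glycidic acid salts) should then give the bis(α-hydroxy acid) F1. Methylation with MeI and KHCO3 in DMF returns to the route at 22.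

**Step 11.** Incomplete facial control is the main danger, because the branched, stereogenic 2-substituent may be mismatched with the catalyst and every lapse is doubled by the two sites. Alkoxide opening of the 2,2-disubstituted epoxy alcohol on the Lewis-acidic titanium centre is the second danger. The fallback sets out from 13 and replaces the metal-directed epoxidation by iminium catalysis. A diarylprolinol silyl ether (the enantiomer that gives the S-configured formyl oxirane) with aqueous H2O2 should epoxidise the α-substituted acrolein to 16, which is isolated in this case. Oxidation with NaClO2 (NaH2PO4, 2-methyl-2-butene, t-BuOH–H2O) comes back to the route at 17. The detour makes no compound outside the list (F0) and bypasses steps 10 to 12.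

**Step 12.** Acid-promoted hydrolysis of the epoxide in the aqueous medium (acetic acid is liberated), decarboxylative decomposition of the free glycidic acid on concentration, and attack of the iodine reagent on the electron-rich rings are the likely failures. The fallback sets out from 15 and postpones the oxidation until the epoxide has been consumed. Silylation (t-BuMe2SiCl, imidazole) gives the bis(epoxy silyl ether) F2, which cannot undergo epoxide migration. Opening with 21 and catalytic CuI, now with no carbonyl group present, gives the bis(tertiary alcohol) F3; silyl migration to the new alkoxide would be harmless. Bu4NF gives the bis(1,2-diol) F4. TEMPO with NaClO2 and catalytic NaOCl at pH 6.7 oxidises the primary hydroxyls to the hydroxy acid F1 already described, and methylation returns to the route at 22.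

**Step 17.** Slow hydrogenolysis of the two aliphatic benzyl ethers compared with the four aryl benzyl ethers could leave partly protected material, and ring closure could stay incomplete without enough acid. The fallback sets out from 22 and uses an ionic, not a reductive, cleavage: BCl3 with pentamethylbenzene as cation scavenger in CH2Cl2 at −78 °C removes all six benzyl groups, and the acidic work-up closes both lactones, arriving at 24. It makes no compound outside the list (F0).

## Further compounds

F1 | step 16 | bis(α-hydroxy acid): 22 with both methyl esters replaced by carboxylic acids, configuration as in 22 | c1(C[C@H](COCc2ccccc2)[C@@](O)(C(=O)O)Cc2ccc(OCc3ccccc3)c(OC)c2)cc(OC)c(OCc2ccccc2)c(c1)-c1cc(C[C@H](COCc2ccccc2)[C@@](O)(C(=O)O)Cc2ccc(OCc3ccccc3)c(OC)c2)cc(OC)c1OCc1ccccc1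
F0 | step 11 | none | none
F2 | step 12 | bis(epoxy silyl ether): 15 with both primary hydroxyls as tert-butyldimethylsilyl ethers, configuration as in 15 | c1(C[C@H](COCc2ccccc2)[C@]2(CO2)CO[Si](C)(C)C(C)(C)C)cc(OC)c(OCc2ccccc2)c(c1)-c1cc(C[C@H](COCc2ccccc2)[C@]2(CO2)CO[Si](C)(C)C(C)(C)C)cc(OC)c1OCc1ccccc1
F3 | step 12 | bis(tertiary alcohol): 22 with each CO2Me replaced by CH2OSi(t-Bu)Me2, same spatial arrangement at C8 and C8' | c1(C[C@H](COCc2ccccc2)[C@@](O)(CO[Si](C)(C)C(C)(C)C)Cc2ccc(OCc3ccccc3)c(OC)c2)cc(OC)c(OCc2ccccc2)c(c1)-c1cc(C[C@H](COCc2ccccc2)[C@@](O)(CO[Si](C)(C)C(C)(C)C)Cc2ccc(OCc3ccccc3)c(OC)c2)cc(OC)c1OCc1ccccc1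
F4 | step 12 | bis(1,2-diol): 22 with each CO2Me replaced by CH2OH, same spatial arrangement at C8 and C8' | c1(C[C@H](COCc2ccccc2)[C@@](O)(CO)Cc2ccc(OCc3ccccc3)c(OC)c2)cc(OC)c(OCc2ccccc2)c(c1)-c1cc(C[C@H](COCc2ccccc2)[C@@](O)(CO)Cc2ccc(OCc3ccccc3)c(OC)c2)cc(OC)c1OCc1ccccc1
F0 | step 17 | none | none
A1 | alternative 1 | bis(α-acetyl-α-benzyl lactone) tetrapivalate: target skeleton with C8–C(O)CH3 in place of C8–OH and four phenol pivalates | c1(C[C@@H]2COC(=O)[C@@]2(C(C)=O)Cc2ccc(OC(=O)C(C)(C)C)c(OC)c2)cc(OC)c(OC(=O)C(C)(C)C)c(c1)-c1cc(C[C@@H]2COC(=O)[C@@]2(C(C)=O)Cc2ccc(OC(=O)C(C)(C)C)c(OC)c2)cc(OC)c1OC(=O)C(C)(C)C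
A2 | alternative 1 | bis(tertiary acetate) of the tetrapivaloyl target | c1(C[C@@H]2COC(=O)[C@@]2(OC(C)=O)Cc2ccc(OC(=O)C(C)(C)C)c(OC)c2)cc(OC)c(OC(=O)C(C)(C)C)c(c1)-c1cc(C[C@@H]2COC(=O)[C@@]2(OC(C)=O)Cc2ccc(OC(=O)C(C)(C)C)c(OC)c2)cc(OC)c1OC(=O)C(C)(C)C
A3 | alternative 2 | iodomethyl lactone: α-[4-(benzyloxy)-3-methoxybenzyl]-β-(iodomethyl)-α-(triethylsilyloxy)-γ-butyrolactone, arrangement as in the target | IC[C@@H]1COC(=O)[C@@]1(O[Si](CC)(CC)CC)Cc1ccc(OCc2ccccc2)c(OC)c1
A4 | alternative 2 | alkylzinc iodide derived from A3 | I[Zn]C[C@@H]1COC(=O)[C@@]1(O[Si](CC)(CC)CC)Cc1ccc(OCc2ccccc2)c(OC)c1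
A5 | alternative 2 | 2,2'-bis(benzyloxy)-3,3'-dimethoxybiphenyl-5,5'-diyl bis(trifluoromethanesulfonate) | c1(OS(=O)(=O)C(F)(F)F)cc(OC)c(OCc2ccccc2)c(c1)-c1cc(OS(=O)(=O)C(F)(F)F)cc(OC)c1OCc1ccccc1
A6 | alternative 2 | fully protected target (two triethylsilyl ethers, four benzyl ethers) | c1(C[C@@H]2COC(=O)[C@@]2(O[Si](CC)(CC)CC)Cc2ccc(OCc3ccccc3)c(OC)c2)cc(OC)c(OCc2ccccc2)c(c1)-c1cc(C[C@@H]2COC(=O)[C@@]2(O[Si](CC)(CC)CC)Cc2ccc(OCc3ccccc3)c(OC)c2)cc(OC)c1OCc1ccccc1
A7 | alternative 3 | bis[(R)-5-aryl-furan-2(5H)-one] on the dibenzylated biaryl core | c1([C@@H]2OC(=O)C=C2)cc(OC)c(OCc2ccccc2)c(c1)-c1cc([C@@H]2OC(=O)C=C2)cc(OC)c1OCc1ccccc1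
A8 | alternative 3 | bis(trans-β-{[dimethyl(isopropoxy)silyl]methyl}-γ-aryl lactone) | c1([C@@H]2OC(=O)C[C@H]2C[Si](C)(C)OC(C)C)cc(OC)c(OCc2ccccc2)c(c1)-c1cc([C@@H]2OC(=O)C[C@H]2C[Si](C)(C)OC(C)C)cc(OC)c1OCc1ccccc1
A9 | alternative 3 | bis[β-(arylmethyl)-γ-butyrolactone] with free phenols, C8' as in the target | c1(C[C@@H]2COC(=O)C2)cc(OC)c(O)c(c1)-c1cc(C[C@@H]2COC(=O)C2)cc(OC)c1O
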